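**Retrosynthetic overview**

1. Eupaheliangolide A ⇐ its C10 silyl ether ⇐ key ring expansion: the five-membered butenolide (C3–C6 plus ring O) becomes the ten-membered carbocycle when the E-alkenyl carbon C2 is acylated intramolecularly by the lactone carbonyl C3; the expelled C6 alkoxide closes the α-methylene-γ-lactone on C12 in the same operation.
2. Ring-expansion precursor ⇐ C6–C7 bond by Lewis-base-catalysed vinylogous allylic alkylation of a Morita–Baylis–Hillman (MBH) carbonate with 3-methyl-2-silyloxyfuran (sets C6 and C7).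
3. MBH carbonate ⇐ C7–C11 bond by MBH reaction of an α-tigloyloxy aldehyde with methyl acrylate.
4. Aldehyde ⇐ C10–C1 bond by chelation-controlled ethynylation (sets C10) of the proline aldol product of acetone and 2,2-dimethoxyacetaldehyde (C8–C9 bond, sets C8); the alkyne is turned into the E-alkenyl iodide.
5. Ring order: butenolide (purchased) → ten-membered carbocycle and trans γ-lactone together in the ring expansion; no other ring is built.

Assumption: positions are given in germacranolide numbering (C1–C10 carbocycle, C11–C13 lactone unit, C14/C15 methyls); descriptors in names are the CIP descriptors of the compound named.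

**Route**

Step 1
Reactants: 1 acetone; 2 2,2-dimethoxyacetaldehyde
Product: 3 (4R)-4-hydroxy-5,5-dimethoxypentan-2-one
Conditions: L-proline (30 mol %), acetone/DMSO (1:4), 25 °C
Reagents that add atoms: none
Why: Proline-catalysed direct asymmetric aldol (enamine catalysis); the acetone enamine of L-proline adds to the non-enolisable aldehyde through the carboxylic-acid-organised chair transition state, which sets C8 as R.

Step 2
Reactants: 3 (4R)-4-hydroxy-5,5-dimethoxypentan-2-one; 4 ethynylmagnesium bromide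
Product: 5 (3R,5R)-6,6-dimethoxy-3-methylhex-1-yne-3,5-diol
Conditions: 4 (3 equiv), THF, −78 to −20 °C; then aq. NH4Cl
Reagents that add atoms: none
Why: Chelation-controlled Grignard addition to a β-hydroxy ketone; the magnesium alkoxide from the first equivalent holds the ketone in a six-membered chelate and the acetylide adds anti to the C8 substituent, giving the 8,10-anti diol (C10 R).

Step 3
Reactants: 5 (3R,5R)-6,6-dimethoxy-3-methylhex-1-yne-3,5-diol
Product: 7 (1E,3R,5R)-1-iodo-6,6-dimethoxy-3-methylhex-1-ene-3,5-diol, via alkenylstannane 6 (not isolated)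
Conditions: Bu3SnH, PdCl2(PPh3)2 (2 mol %), THF, 0 °C; then I2, CH2Cl2, 0 °C
Reagents that add atoms: iodine, II (the tin group of 6 comes from tributyltin hydride, CCCC[SnH](CCCC)CCCC, and is lost again)
Why: Palladium-catalysed syn-hydrostannation puts tin on the terminal carbon trans to the carbinol carbon (the usual outcome for tertiary propargylic alcohols), and iododestannylation with retention fixes the E-alkenyl iodide.

Step 4
Reactants: 7 (1E,3R,5R)-1-iodo-6,6-dimethoxy-3-methylhex-1-ene-3,5-diol; 8 (2E)-2-methylbut-2-enoyl chloride (tigloyl chloride)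
Product: 10 (2R,4R,5E)-4-[(tert-butyldimethylsilyl)oxy]-6-iodo-1,1-dimethoxy-4-methylhex-5-en-2-yl (2E)-2-methylbut-2-enoate, via monotiglate 9 (not isolated)
Conditions: pyridine, 4-(dimethylamino)pyridine (cat.), CH2Cl2, 0 °C; then TBSOTf, 2,6-lutidine, 0 to 25 °C
Reagents that add atoms: tert-butyldimethylsilyl trifluoromethanesulfonate, CC(C)(C)[Si](C)(C)OS(=O)(=O)C(F)(F)F
Why: Nucleophile-catalysed acylation by the acid chloride occurs only at the secondary alcohol, and silyl triflate silylation then caps the tertiary alcohol so that the later aldehyde cannot close to a lactol; no stereocentre is touched.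

Step 5
Reactants: 10 (2R,4R,5E)-4-[(tert-butyldimethylsilyl)oxy]-6-iodo-1,1-dimethoxy-4-methylhex-5-en-2-yl (2E)-2-methylbut-2-enoate
Product: 11 (2R,4R,5E)-4-[(tert-butyldimethylsilyl)oxy]-6-iodo-4-methyl-1-oxohex-5-en-2-yl (2E)-2-methylbut-2-enoate
Conditions: TsOH·H2O (0.2 equiv), acetone/H2O (10:1), 40 °C
Reagents that add atoms: water, O
Why: Acid-catalysed acetal hydrolysis unmasks the aldehyde; the hindered tertiary silyl ether and the tiglate survive the mild aqueous acid and C8 is not enolised.

Step 6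
Reactants: 11 (2R,4R,5E)-4-[(tert-butyldimethylsilyl)oxy]-6-iodo-4-methyl-1-oxohex-5-en-2-yl (2E)-2-methylbut-2-enoate; 12 methyl acrylate
Product: 13 methyl (4R,6R,7E)-6-[(tert-butyldimethylsilyl)oxy]-3-hydroxy-8-iodo-6-methyl-2-methylidene-4-{[(2E)-2-methylbut-2-enoyl]oxy}oct-7-enoate (C3 epimers)
Conditions: 1,4-diazabicyclo[2.2.2]octane (1 equiv), 12 (5 equiv), 1,4-dioxane/H2O (1:1), 25 °C
Reagents that add atoms: none
Why: Morita–Baylis–Hillman reaction; the amine–acrylate zwitterion adds to the electrophilic α-acyloxy aldehyde and forms the C7–C11 bond, and the new carbinol centre may be a mixture because it is erased in step 9.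

Step 7
Reactants: 13 methyl (4R,6R,7E)-6-[(tert-butyldimethylsilyl)oxy]-3-hydroxy-8-iodo-6-methyl-2-methylidene-4-{[(2E)-2-methylbut-2-enoyl]oxy}oct-7-enoate
Product: 14 methyl (4R,6R,7E)-3-[(tert-butoxycarbonyl)oxy]-6-[(tert-butyldimethylsilyl)oxy]-8-iodo-6-methyl-2-methylidene-4-{[(2E)-2-methylbut-2-enoyl]oxy}oct-7-enoate (C3 epimers)
Conditions: Boc2O, 4-(dimethylamino)pyridine (10 mol %), CH2Cl2, 0 °C
Reagents that add atoms: di-tert-butyl dicarbonate, CC(C)(C)OC(=O)OC(=O)OC(C)(C)C
Why: 4-(Dimethylamino)pyridine-catalysed carbonate formation turns the allylic alcohol into an SN2′ leaving group that releases tert-butoxide on ionisation.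

Step 8
Reactants: 15 3-methylfuran-2(5H)-one
Product: 16 tert-butyldimethyl[(3-methylfuran-2-yl)oxy]silane
Conditions: TBSOTf, Et3N, CH2Cl2, 0 °C
Reagents that add atoms: tert-butyldimethylsilyl trifluoromethanesulfonate, CC(C)(C)[Si](C)(C)OS(=O)(=O)C(F)(F)F
Why: Soft enolisation and O-silylation of the butenolide (silyl dienol ether formation) gives the aromatic 2-silyloxyfuran, nucleophilic at its C5 (the future C6).

Step 9
Reactants: 14 methyl (4R,6R,7E)-3-[(tert-butoxycarbonyl)oxy]-6-[(tert-butyldimethylsilyl)oxy]-8-iodo-6-methyl-2-methylidene-4-{[(2E)-2-methylbut-2-enoyl]oxy}oct-7-enoate; 16 tert-butyldimethyl[(3-methylfuran-2-yl)oxy]silane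
Product: 17 methyl (3R,4R,6R,7E)-6-[(tert-butyldimethylsilyl)oxy]-8-iodo-6-methyl-3-[(2R)-4-methyl-5-oxo-2,5-dihydrofuran-2-yl]-2-methylidene-4-{[(2E)-2-methylbut-2-enoyl]oxy}oct-7-enoate
Conditions: hydroquinidine 1,4-phthalazinediyl diether (10 mol %), toluene, 4 Å molecular sieves, 25 °C
Reagents that add atoms: none
Why: Lewis-base-catalysed SN2′–SN2′ allylic alkylation of an MBH carbonate with a 2-silyloxyfuran (vinylogous, γ-selective); the cinchona amine displaces the carbonate, the released tert-butoxide desilylates 16, and the furanolate attacks the chiral allylammonium ion pair at C7 so that C6 and C7 are set together (6R,7R; butenolide oxygen syn to the acrylate carbon and anti to the C8 oxygen), with the C8 centre intended to reinforce the catalyst's facial choice.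

Step 10
Reactants: 17 methyl (3R,4R,6R,7E)-6-[(tert-butyldimethylsilyl)oxy]-8-iodo-6-methyl-3-[(2R)-4-methyl-5-oxo-2,5-dihydrofuran-2-yl]-2-methylidene-4-{[(2E)-2-methylbut-2-enoyl]oxy}oct-7-enoate
Product: 19 (3aR,4R,6R,7E,10Z,11aR)-6-[(tert-butyldimethylsilyl)oxy]-6,10-dimethyl-3-methylidene-2,9-dioxo-2,3,3a,4,5,6,9,11a-octahydrocyclodeca[b]furan-4-yl (2E)-2-methylbut-2-enoate, via seco hydroxy ester 18 (not isolated)
Conditions: NiBr2(MeOCH2CH2OMe) (20 mol %), 4,4'-di-tert-butyl-2,2'-bipyridine (24 mol %), Zn (3 equiv), MgBr2·OEt2 (1 equiv), N,N-dimethylacetamide, 2 mM (slow addition), 40 °C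
Reagents that add atoms: none
Why: Proposed new method: nickel-catalysed reductive ring-expanding acyl transfer, in which zerovalent nickel inserts into the alkenyl C–I bond, the alkenylnickel adds to the magnesium-activated butenolide carbonyl (the 1,2-insertion/alkoxide-expulsion sequence known for alkenylnickel additions to esters in five-membered ring closures), and the nickel hemiketal collapses with C3–O cleavage so that the five-membered lactone ring becomes the ten-membered dienone with the Z C4=C5 and E C1=C2 geometries carried over unchanged; the freed C6 alkoxide then closes the trans γ-lactone on the methyl ester (irreversible driving force, C6 and C7 untouched) and zinc returns divalent nickel to zerovalent nickel; the closest known reaction types are the samarium-diiodide-promoted intramolecular nucleophilic acyl substitution of halo-lactones (ring expansion to medium carbocycles) and the Nozaki–Hiyama–Kishi closure of ten-membered germacranolide rings.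

Step 11
Reactants: 19 (3aR,4R,6R,7E,10Z,11aR)-6-[(tert-butyldimethylsilyl)oxy]-6,10-dimethyl-3-methylidene-2,9-dioxo-2,3,3a,4,5,6,9,11a-octahydrocyclodeca[b]furan-4-yl (2E)-2-methylbut-2-enoate
Product: 20 eupaheliangolide A, (3aR,4R,6R,7E,10Z,11aR)-6-hydroxy-6,10-dimethyl-3-methylidene-2,9-dioxo-2,3,3a,4,5,6,9,11a-octahydrocyclodeca[b]furan-4-yl (2E)-2-methylbut-2-enoate
Conditions: HF·pyridine, pyridine, THF, 0 to 25 °C
Reagents that add atoms: none
Why: Fluoride-mediated cleavage of the tertiary silyl ether (Si–F bond formation) under pyridine-buffered conditions leaves the α-methylene lactone, the dienone and the tiglate intact and affects no stereocentre.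

**Compound list**

1 | acetone | CC(C)=O | starting material
2 | 2,2-dimethoxyacetaldehyde | COC(OC)C=O | starting material
3 | (4R)-4-hydroxy-5,5-dimethoxypentan-2-one | COC(OC)[C@H](O)CC(C)=O | intermediate
4 | ethynylmagnesium bromide | C#C[Mg]Br | starting material
5 | (3R,5R)-6,6-dimethoxy-3-methylhex-1-yne-3,5-diol | COC(OC)[C@H](O)C[C@@](C)(O)C#C | intermediate
6 | (1E,3R,5R)-6,6-dimethoxy-3-methyl-1-(tributylstannyl)hex-1-ene-3,5-diol | COC(OC)[C@H](O)C[C@@](C)(O)/C=C/[Sn](CCCC)(CCCC)CCCC | intermediate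
7 | (1E,3R,5R)-1-iodo-6,6-dimethoxy-3-methylhex-1-ene-3,5-diol | COC(OC)[C@H](O)C[C@@](C)(O)/C=C/I | intermediate
8 | (2E)-2-methylbut-2-enoyl chloride (tigloyl chloride) | C/C=C(\C)C(=O)Cl | starting material
9 | (2R,4R,5E)-4-hydroxy-6-iodo-1,1-dimethoxy-4-methylhex-5-en-2-yl (2E)-2-methylbut-2-enoate | COC(OC)[C@H](OC(=O)/C(C)=C/C)C[C@@](C)(O)/C=C/I | intermediate
10 | (2R,4R,5E)-4-[(tert-butyldimethylsilyl)oxy]-6-iodo-1,1-dimethoxy-4-methylhex-5-en-2-yl (2E)-2-methylbut-2-enoate | COC(OC)[C@H](OC(=O)/C(C)=C/C)C[C@@](C)(O[Si](C)(C)C(C)(C)C)/C=C/I | intermediate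
11 | (2R,4R,5E)-4-[(tert-butyldimethylsilyl)oxy]-6-iodo-4-methyl-1-oxohex-5-en-2-yl (2E)-2-methylbut-2-enoate | O=C[C@H](OC(=O)/C(C)=C/C)C[C@@](C)(O[Si](C)(C)C(C)(C)C)/C=C/I | intermediate
12 | methyl acrylate | C=CC(=O)OC | starting material
13 | methyl (4R,6R,7E)-6-[(tert-butyldimethylsilyl)oxy]-3-hydroxy-8-iodo-6-methyl-2-methylidene-4-{[(2E)-2-methylbut-2-enoyl]oxy}oct-7-enoate (C3 epimers) | C=C(C(=O)OC)C(O)[C@H](OC(=O)/C(C)=C/C)C[C@@](C)(O[Si](C)(C)C(C)(C)C)/C=C/I | intermediate
14 | methyl (4R,6R,7E)-3-[(tert-butoxycarbonyl)oxy]-6-[(tert-butyldimethylsilyl)oxy]-8-iodo-6-methyl-2-methylidene-4-{[(2E)-2-methylbut-2-enoyl]oxy}oct-7-enoate (C3 epimers) | C=C(C(=O)OC)C(OC(=O)OC(C)(C)C)[C@H](OC(=O)/C(C)=C/C)C[C@@](C)(O[Si](C)(C)C(C)(C)C)/C=C/I | intermediate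
15 | 3-methylfuran-2(5H)-one | CC1=CCOC1=O | starting material
16 | tert-butyldimethyl[(3-methylfuran-2-yl)oxy]silane | Cc1ccoc1O[Si](C)(C)C(C)(C)C | intermediate
17 | methyl (3R,4R,6R,7E)-6-[(tert-butyldimethylsilyl)oxy]-8-iodo-6-methyl-3-[(2R)-4-methyl-5-oxo-2,5-dihydrofuran-2-yl]-2-methylidene-4-{[(2E)-2-methylbut-2-enoyl]oxy}oct-7-enoate | CC1=C[C@H]([C@H](C(=C)C(=O)OC)[C@H](OC(=O)/C(C)=C/C)C[C@@](C)(O[Si](C)(C)C(C)(C)C)/C=C/I)OC1=O | intermediate
18 | methyl 2-[(1S,2R,4R,5E,8Z,10R)-4-[(tert-butyldimethylsilyl)oxy]-10-hydroxy-4,8-dimethyl-2-{[(2E)-2-methylbut-2-enoyl]oxy}-7-oxocyclodeca-5,8-dien-1-yl]prop-2-enoate | C=C(C(=O)OC)[C@@H]1[C@H](OC(=O)/C(C)=C/C)C[C@@](C)(O[Si](C)(C)C(C)(C)C)/C=C/C(=O)/C(C)=C\[C@H]1O | intermediate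
19 | (3aR,4R,6R,7E,10Z,11aR)-6-[(tert-butyldimethylsilyl)oxy]-6,10-dimethyl-3-methylidene-2,9-dioxo-2,3,3a,4,5,6,9,11a-octahydrocyclodeca[b]furan-4-yl (2E)-2-methylbut-2-enoate | C=C1C(=O)O[C@@H]2/C=C(/C)C(=O)/C=C/[C@](C)(O[Si](C)(C)C(C)(C)C)C[C@@H](OC(=O)/C(C)=C/C)[C@@H]12 | intermediate
20 | eupaheliangolide A, (3aR,4R,6R,7E,10Z,11aR)-6-hydroxy-6,10-dimethyl-3-methylidene-2,9-dioxo-2,3,3a,4,5,6,9,11a-octahydrocyclodeca[b]furan-4-yl (2E)-2-methylbut-2-enoate | C=C1C(=O)O[C@@H]2/C=C(/C)C(=O)/C=C/[C@](C)(O)C[C@@H](OC(=O)/C(C)=C/C)[C@@H]12 | target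

**Totals and risks**

Total step count: 11. Longest linear sequence: 10 (steps 1–7 and 9–11; step 8 is a one-step side branch).

The three steps most likely to fail:

Step 10 (the proposed ring expansion). Alkenylnickel addition to an unactivated lactone carbonyl in a ten-membered closure is unproven. Hydrodehalogenation, dimerisation, or insertion into the acrylate or butenolide alkenes may win.

Step 9 (allylic alkylation). Three contiguous stereocentres must come out as (6R,7R,8R) from an ion-pair transition state on an aliphatic, α-oxygenated MBH carbonate, and which relative configuration this reaction delivers on such a substrate is not established. The butenolide C6–H can also epimerise under the basic conditions.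

Step 6 (MBH reaction). The α-acyloxy aldehyde can epimerise at C8 or decompose during the slow amine-mediated reaction. Fallback setting out from 11 and coming back at 13: hydroalumination of methyl propiolate with iBu2AlH in the presence of N-methylmorpholine N-oxide gives methyl 2-[bis(2-methylpropyl)alumanyl]prop-2-enoate F1, which adds to 11 at −78 °C (vinylalumination) and gives 13 after aqueous work-up without any amine base.

Further compounds

F1 | step 6 | methyl 2-[bis(2-methylpropyl)alumanyl]prop-2-enoate | C=C(C(=O)OC)[Al](CC(C)C)CC(C)C
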